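**Retrosynthetic overview**
- The oxepanone is closed last by acid-catalysed 7-endo opening of a trisubstituted epoxide by the ring hydroxyl, followed by oxidation of the resulting carbinol.
- The cyclohexane is assembled on (S)-4-hydroxy-2,4-dimethylcyclohexenone by alkoxide-directed 1,4-addition of the hydroazulene Grignard reagent (fragment union), then enolate alkylation to set the quaternary methyl carbon.
- The hydroazulene side chain comes from an Eschenmoser–Claisen [3,3] shift on a cycloheptenol, which transfers C–O chirality to the hindered ring carbon and places the trisubstituted olefin.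
- The cycloheptenone is closed by ring-closing metathesis on a cyclopentane whose gem-dimethyl quaternary carbon–ring bond is made by a Claisen [3,3] rearrangement of a tertiary allyl isobutenyl ether (the key step); trans-epoxide opening then sets the cis ring fusion and the tertiary alcohol.
- Ring order: cyclopentene, then cycloheptene (hydroazulene fragment); cyclohexene (second fragment); union; oxepane. Both fragments come from (S)-linalool.

Assumption: (S)-(+)-linalool (coriandrol) of high enantiomeric purity is bought; carbinol centres that are later oxidised or enolised are carried as epimer mixtures. The route is a paper design and has not been run.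

Step 1
Reactants: 1 (S)-(+)-linalool
Product: 2 (1S)-1-methylcyclopent-2-en-1-ol
Conditions: second-generation Grubbs catalyst RuCl2(=CHPh)(H2IMes)(PCy3) (0.5 mol%), CH2Cl2, 40 °C
Reagents that add atoms: none
Why: Ring-closing metathesis of the 1,6-diene expels 2-methylpropene and leaves the tertiary carbinol centre of linalool untouched.

Step 2
Reactants: 2 (1S)-1-methylcyclopent-2-en-1-ol
Product: 3 (3S)-3-methyl-3-[(2-methylprop-2-en-1-yl)oxy]cyclopent-1-ene
Conditions: KH, THF, 0 °C; CH2=C(CH3)CH2Cl, Bu4NI (cat.), rt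
Reagents that add atoms: 3-chloro-2-methylprop-1-ene, C=C(C)CCl
Why: Williamson etherification of the potassium alkoxide with a reactive allylic chloride touches no stereocentre.

Step 3
Reactants: 3 (3S)-3-methyl-3-[(2-methylprop-2-en-1-yl)oxy]cyclopent-1-ene
Product: 5 2-methyl-2-[(1R)-3-methylcyclopent-2-en-1-yl]propanal, via isobutenyl ether 4 (not isolated)
Conditions: KOt-Bu (0.3 equiv), DMSO, 60 °C; then xylenes, 140 °C, sealed tube
Reagents that add atoms: none
Why: Base-mediated allyl-to-propenyl isomerisation gives the allyl vinyl ether, whose Claisen [3,3]-sigmatropic rearrangement forms the quaternary carbon–ring bond suprafacially on the face that carried oxygen, so the carbinol chirality is relayed to the new ring stereocentre (R).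

Step 4
Reactants: 5 2-methyl-2-[(1R)-3-methylcyclopent-2-en-1-yl]propanal
Product: 6 (3R)-1-methyl-3-(2-methylbut-3-en-2-yl)cyclopent-1-ene
Conditions: Ph3PCH3Br, KOt-Bu, THF, 0 °C to rt
Reagents that add atoms: methyltriphenylphosphonium bromide, C[P+](c1ccccc1)(c1ccccc1)c1ccccc1.[Br-]
Why: Wittig methylenation of a non-enolisable neopentyl aldehyde cannot epimerise the adjacent ring stereocentre.

Step 5
Reactants: 6 (3R)-1-methyl-3-(2-methylbut-3-en-2-yl)cyclopent-1-ene
Product: 7 (1R,4S,5S)-1-methyl-4-(2-methylbut-3-en-2-yl)-6-oxabicyclo[3.1.0]hexane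
Conditions: mCPBA (1.05 equiv), NaHCO3, CH2Cl2, 0 °C
Reagents that add atoms: 3-chloroperoxybenzoic acid, O=C(OO)c1cccc(Cl)c1
Why: Prilezhaev epoxidation picks the electron-rich trisubstituted ring olefin over the neopentyl vinyl group and occurs on the face trans to the bulky tert-alkyl substituent.

Step 6
Reactants: 7 (1R,4S,5S)-1-methyl-4-(2-methylbut-3-en-2-yl)-6-oxabicyclo[3.1.0]hexane
Product: 8 2-[(1R,2R,5R)-2-hydroxy-2-methyl-5-(2-methylbut-3-en-2-yl)cyclopentyl]acetonitrile
Conditions: CH3CN, n-BuLi, THF, −78 °C; then 7, −78 to 40 °C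
Reagents that add atoms: acetonitrile, CC#N
Why: SN2 opening of the epoxide at its secondary carbon with inversion places the cyanomethyl group cis to the tert-alkyl chain (future cis ring fusion) and leaves the tertiary hydroxyl trans to both.

Step 7
Reactants: 8 2-[(1R,2R,5R)-2-hydroxy-2-methyl-5-(2-methylbut-3-en-2-yl)cyclopentyl]acetonitrile
Product: 10 1-[(1R,2R,5R)-2-hydroxy-2-methyl-5-(2-methylbut-3-en-2-yl)cyclopentyl]-3-methylbut-3-en-2-one, via N-magnesio ketimine 9 (not isolated)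
Conditions: CH2=C(CH3)MgBr (3.5 equiv), CuBr·SMe2 (5 mol%), THF, 50 °C; then 1 M HCl, 0 °C
Reagents that add atoms: isopropenylmagnesium bromide, C=C(C)[Mg]Br; water, O
Why: Grignard addition to the nitrile stops at the metallo-imine, which hydrolyses to the isopropenyl ketone without touching a stereocentre.

Step 8
Reactants: 10 1-[(1R,2R,5R)-2-hydroxy-2-methyl-5-(2-methylbut-3-en-2-yl)cyclopentyl]-3-methylbut-3-en-2-one
Product: 11 (1R,3aR,8aR)-1-hydroxy-1,4,4,6-tetramethyl-2,3,3a,4,8,8a-hexahydroazulen-7(1H)-one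
Conditions: second-generation Hoveyda–Grubbs catalyst RuCl2(H2IMes)(=CH-C6H4-2-Oi-Pr) (5 mol%), toluene (2 mM), 80 °C
Reagents that add atoms: none
Why: Ring-closing metathesis between the neopentyl vinyl group and the methacryloyl unit closes the seven-membered enone, helped by the gem-dimethyl group and the cis disposition of the two chains.

Step 9
Reactants: 11 (1R,3aR,8aR)-1-hydroxy-1,4,4,6-tetramethyl-2,3,3a,4,8,8a-hexahydroazulen-7(1H)-one
Product: 12 (1R,3aR,7S,8aR)-1,4,4,6-tetramethyl-1,2,3,3a,4,7,8,8a-octahydroazulene-1,7-diol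
Conditions: NaBH4, CeCl3·7H2O, MeOH, −78 °C
Reagents that add atoms: none
Why: Luche 1,2-reduction delivers hydride from the convex face of the cis-fused bicycle (the face of the ring-fusion hydrogens), so the new hydroxyl (7S) lies on the concave face.

Step 10
Reactants: 12 (1R,3aR,7S,8aR)-1,4,4,6-tetramethyl-1,2,3,3a,4,7,8,8a-octahydroazulene-1,7-diol
Product: 14 2-[(1R,3aR,5S,8aR)-1-hydroxy-1,4,4,6-tetramethyl-1,2,3,3a,4,5,8,8a-octahydroazulen-5-yl]-N,N-dimethylacetamide, via ketene N,O-acetal 13 (not isolated)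
Conditions: CH3C(OCH3)2N(CH3)2 (5 equiv), xylenes, 140 °C
Reagents that add atoms: N,N-dimethylacetamide dimethyl acetal, CC(OC)(OC)N(C)C
Why: Eschenmoser–Claisen [3,3]-sigmatropic rearrangement forms the C–C bond next to the quaternary carbon on the face that carried the allylic oxygen (5S) and moves the olefin to its final trisubstituted position.

Step 11
Reactants: 14 2-[(1R,3aR,5S,8aR)-1-hydroxy-1,4,4,6-tetramethyl-1,2,3,3a,4,5,8,8a-octahydroazulen-5-yl]-N,N-dimethylacetamide
Product: 15 (1R,3aR,5S,8aR)-5-(2-hydroxyethyl)-1,4,4,6-tetramethyl-1,2,3,3a,4,5,8,8a-octahydroazulen-1-ol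
Conditions: LiEt3BH (4 equiv), THF, 0 °C to rt
Reagents that add atoms: none
Why: Lithium triethylborohydride reduces the tertiary amide to the primary alcohol with C–N cleavage and leaves the olefin and tertiary alcohol alone.

Step 12
Reactants: 15 (1R,3aR,5S,8aR)-5-(2-hydroxyethyl)-1,4,4,6-tetramethyl-1,2,3,3a,4,5,8,8a-octahydroazulen-1-ol
Product: 16 (1R,3aR,5S,8aR)-5-(2-iodoethyl)-1,4,4,6-tetramethyl-1,2,3,3a,4,5,8,8a-octahydroazulen-1-ol
Conditions: I2, PPh3, imidazole, CH2Cl2, 0 °C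
Reagents that add atoms: iodine, II
Why: Appel-type iodination converts only the primary alcohol, the hindered tertiary alcohol being inert at 0 °C.

Step 13
Reactants: 1 (S)-(+)-linalool
Product: 18 (3S)-3,7-dimethylocta-1,7-diene-3,6-diol (C-6 epimers), via allylic hydroperoxide 17 (not isolated)
Conditions: O2, visible light, tetraphenylporphyrin (cat.), CH2Cl2, 0 °C; then PPh3; chromatographic removal of the regioisomeric diol
Reagents that add atoms: dioxygen, O=O
Why: Schenck ene reaction of singlet oxygen occurs only at the trisubstituted olefin, and the regioisomer with the secondary C–O bond and isopropenyl group is kept after phosphine reduction; the carbinol centre is untouched.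

Step 14
Reactants: 18 (3S)-3,7-dimethylocta-1,7-diene-3,6-diol
Product: 19 (4S)-2,4-dimethylcyclohex-2-ene-1,4-diol (C-1 epimers)
Conditions: second-generation Grubbs catalyst RuCl2(=CHPh)(H2IMes)(PCy3) (2 mol%), CH2Cl2, 40 °C
Reagents that add atoms: none
Why: Ring-closing metathesis of the vinyl and isopropenyl groups gives the six-membered trisubstituted olefin with loss of ethene.

Step 15
Reactants: 19 (4S)-2,4-dimethylcyclohex-2-ene-1,4-diol
Product: 20 (4S)-4-hydroxy-2,4-dimethylcyclohex-2-en-1-one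
Conditions: MnO2 (15 equiv), CH2Cl2, rt
Reagents that add atoms: none
Why: Allylic oxidation with MnO2 converts the secondary allylic alcohol of both epimers to the enone and cannot touch the tertiary alcohol.

Step 16
Reactants: 21 5-bromo-2-methylpent-2-ene
Product: 22 3-(2-bromoethyl)-2,2-dimethyloxirane (racemic)
Conditions: mCPBA, NaHCO3, CH2Cl2, 0 °C
Reagents that add atoms: 3-chloroperoxybenzoic acid, O=C(OO)c1cccc(Cl)c1
Why: Prilezhaev epoxidation of the trisubstituted olefin; the epoxide configuration is irrelevant because its secondary carbon ends as the ketone.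

Step 17
Reactants: 22 3-(2-bromoethyl)-2,2-dimethyloxirane
Product: 23 3-(2-iodoethyl)-2,2-dimethyloxirane (racemic)
Conditions: NaI, NaHCO3, acetone, reflux
Reagents that add atoms: sodium iodide, [Na+].[I-]
Why: Finkelstein exchange gives the more reactive primary iodide under neutral conditions that spare the epoxide.

Step 18
Reactants: 16 (1R,3aR,5S,8aR)-5-(2-iodoethyl)-1,4,4,6-tetramethyl-1,2,3,3a,4,5,8,8a-octahydroazulen-1-ol; 20 (4S)-4-hydroxy-2,4-dimethylcyclohex-2-en-1-one
Product: 26 (3R,4S)-2,4-dimethyl-1,4-bis(trimethylsilyloxy)-3-{2-[(1R,3aR,5S,8aR)-1,4,4,6-tetramethyl-1-(trimethylsilyloxy)-1,2,3,3a,4,5,8,8a-octahydroazulen-5-yl]ethyl}cyclohex-1-ene, via Grignard reagent 24 (not isolated), via magnesium enolate 25 (not isolated)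
Conditions: 16: t-BuMgCl (1.0 equiv), THF, 0 °C, then Mg (activated), THF, rt; 20 (1.5 equiv): t-BuMgCl (1.5 equiv), THF, −78 °C; combine, −78 to 0 °C; then TMSCl, Et3N, −78 °C to rt
Reagents that add atoms: chlorotrimethylsilane, C[Si](C)(C)Cl
Why: Alkoxide-directed (ligand-assisted) conjugate addition: the magnesium alkoxide of 20 delivers the alkyl group to the enone β-carbon on the face syn to oxygen (3R), and the regiodefined enolate is trapped as its silyl enol ether.

Step 19
Reactants: 26 tris(trimethylsilyl) enol ether from step 18; 23 3-(2-iodoethyl)-2,2-dimethyloxirane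
Product: 29 (2R,3R,4S)-2-[2-(3,3-dimethyloxiran-2-yl)ethyl]-4-hydroxy-3-{2-[(1R,3aR,5S,8aR)-1-hydroxy-1,4,4,6-tetramethyl-1,2,3,3a,4,5,8,8a-octahydroazulen-5-yl]ethyl}-2,4-dimethylcyclohexan-1-one, via lithium enolate 27 (not isolated), via silylated epoxy ketone 28 (not isolated)
Conditions: MeLi (1.05 equiv), THF, 0 °C; then 23 (3 equiv), HMPA, −40 °C to rt; then TBAF, THF, 0 °C
Reagents that add atoms: none
Why: Methyllithium unmasks the regiodefined lithium enolate, whose SN2 alkylation occurs anti to the adjacent side chain and so fixes the quaternary centre (2R, methyl cis to that chain); fluoride then removes the two tertiary silyl ethers.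

Step 20
Reactants: 29 epoxy ketone diol from step 19
Product: 31 (5aR,6R,7S,9aR)-6-{2-[(1R,3aR,5S,8aR)-1-hydroxy-1,4,4,6-tetramethyl-1,2,3,3a,4,5,8,8a-octahydroazulen-5-yl]ethyl}-2,2,5a,7-tetramethyldecahydrobenzo[b]oxepine-3,7-diol (C-3 epimers), via epoxy triol 30 (not isolated)
Conditions: NaBH4, MeOH, 0 °C; then p-TsOH·H2O (5 mol%), CH2Cl2, 0 °C
Reagents that add atoms: none
Why: Axial hydride attack anti to the axial methyl gives the equatorial alcohol (4R in 30), which opens the protonated epoxide at its tertiary carbon in a 7-endo cyclisation to the trans-fused oxepane.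

Step 21
Reactants: 31 oxepanediol from step 20
Product: 32 target
Conditions: Dess–Martin periodinane, NaHCO3, CH2Cl2, rt
Reagents that add atoms: none
Why: Dess–Martin oxidation converts the only secondary alcohol (both epimers) to the oxepanone, the two tertiary alcohols and the olefin being inert.

**Compound list**
1 | (S)-(+)-linalool, (3S)-3,7-dimethylocta-1,6-dien-3-ol | CC(C)=CCC[C@@](C)(C=C)O | starting material
2 | (1S)-1-methylcyclopent-2-en-1-ol | C[C@@]1(O)C=CCC1 | intermediate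
3 | (3S)-3-methyl-3-[(2-methylprop-2-en-1-yl)oxy]cyclopent-1-ene | C[C@@]1(OCC(C)=C)C=CCC1 | intermediate
4 | (3S)-3-methyl-3-[(2-methylprop-1-en-1-yl)oxy]cyclopent-1-ene (not isolated) | C[C@@]1(OC=C(C)C)C=CCC1 | intermediate
5 | 2-methyl-2-[(1R)-3-methylcyclopent-2-en-1-yl]propanal | O=CC(C)(C)[C@H]1C=C(C)CC1 | intermediate
6 | (3R)-1-methyl-3-(2-methylbut-3-en-2-yl)cyclopent-1-ene | C=CC(C)(C)[C@H]1C=C(C)CC1 | intermediate
7 | (1R,4S,5S)-1-methyl-4-(2-methylbut-3-en-2-yl)-6-oxabicyclo[3.1.0]hexane (epoxide trans to the side chain) | C=CC(C)(C)[C@@H]1CC[C@@]2(C)O[C@@H]12 | intermediate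
8 | 2-[(1R,2R,5R)-2-hydroxy-2-methyl-5-(2-methylbut-3-en-2-yl)cyclopentyl]acetonitrile | N#CC[C@@H]1[C@H](C(C)(C)C=C)CC[C@@]1(C)O | intermediate
9 | N-bromomagnesio ketimine of 10, bromomagnesium alkoxide (not isolated) | C=C(C)C(=N[Mg]Br)C[C@@H]1[C@H](C(C)(C)C=C)CC[C@@]1(C)O[Mg]Br | intermediate
10 | 1-[(1R,2R,5R)-2-hydroxy-2-methyl-5-(2-methylbut-3-en-2-yl)cyclopentyl]-3-methylbut-3-en-2-one | C=C(C)C(=O)C[C@@H]1[C@H](C(C)(C)C=C)CC[C@@]1(C)O | intermediate
11 | (1R,3aR,8aR)-1-hydroxy-1,4,4,6-tetramethyl-2,3,3a,4,8,8a-hexahydroazulen-7(1H)-one | CC1=CC(C)(C)[C@@H]2CC[C@@](C)(O)[C@@H]2CC1=O | intermediate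
12 | (1R,3aR,7S,8aR)-1,4,4,6-tetramethyl-1,2,3,3a,4,7,8,8a-octahydroazulene-1,7-diol | CC1=CC(C)(C)[C@@H]2CC[C@@](C)(O)[C@@H]2C[C@@H]1O | intermediate
13 | (1R,3aR,7S,8aR)-7-{[1-(dimethylamino)ethenyl]oxy}-1,4,4,6-tetramethyl-1,2,3,3a,4,7,8,8a-octahydroazulen-1-ol (not isolated) | CC1=CC(C)(C)[C@@H]2CC[C@@](C)(O)[C@@H]2C[C@@H]1OC(=C)N(C)C | intermediate
14 | 2-[(1R,3aR,5S,8aR)-1-hydroxy-1,4,4,6-tetramethyl-1,2,3,3a,4,5,8,8a-octahydroazulen-5-yl]-N,N-dimethylacetamide | CC1=CC[C@@H]2[C@@H](CC[C@@]2(C)O)C(C)(C)[C@H]1CC(=O)N(C)C | intermediate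
15 | (1R,3aR,5S,8aR)-5-(2-hydroxyethyl)-1,4,4,6-tetramethyl-1,2,3,3a,4,5,8,8a-octahydroazulen-1-ol | CC1=CC[C@@H]2[C@@H](CC[C@@]2(C)O)C(C)(C)[C@H]1CCO | intermediate
16 | (1R,3aR,5S,8aR)-5-(2-iodoethyl)-1,4,4,6-tetramethyl-1,2,3,3a,4,5,8,8a-octahydroazulen-1-ol | CC1=CC[C@@H]2[C@@H](CC[C@@]2(C)O)C(C)(C)[C@H]1CCI | intermediate
17 | (3S)-6-hydroperoxy-3,7-dimethylocta-1,7-dien-3-ol (C-6 epimers, not isolated) | C=C(C)C(OO)CC[C@@](C)(C=C)O | intermediate
18 | (3S)-3,7-dimethylocta-1,7-diene-3,6-diol (C-6 epimers) | C=C(C)C(O)CC[C@@](C)(C=C)O | intermediate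
19 | (4S)-2,4-dimethylcyclohex-2-ene-1,4-diol (C-1 epimers) | CC1=C[C@@](C)(O)CCC1O | intermediate
20 | (4S)-4-hydroxy-2,4-dimethylcyclohex-2-en-1-one | CC1=C[C@@](C)(O)CCC1=O | intermediate
21 | 5-bromo-2-methylpent-2-ene | CC(C)=CCCBr | starting material
22 | 3-(2-bromoethyl)-2,2-dimethyloxirane (racemic) | CC1(C)OC1CCBr | intermediate
23 | 3-(2-iodoethyl)-2,2-dimethyloxirane (racemic) | CC1(C)OC1CCI | intermediate
24 | Grignard reagent of 16 as its chloromagnesium alkoxide (not isolated) | CC1=CC[C@@H]2[C@@H](CC[C@@]2(C)O[Mg]Cl)C(C)(C)[C@H]1CC[Mg]I | intermediate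
25 | magnesium enolate of the conjugate adduct of 24 and 20 (not isolated) | CC1=CC[C@@H]2[C@@H](CC[C@@]2(C)O[Mg]Cl)C(C)(C)[C@H]1CC[C@@H]1C(C)=C(O[Mg]I)CC[C@]1(C)O[Mg]Cl | intermediate
26 | (3R,4S)-2,4-dimethyl-1,4-bis(trimethylsilyloxy)-3-{2-[(1R,3aR,5S,8aR)-1,4,4,6-tetramethyl-1-(trimethylsilyloxy)-1,2,3,3a,4,5,8,8a-octahydroazulen-5-yl]ethyl}cyclohex-1-ene | CC1=CC[C@@H]2[C@@H](CC[C@@]2(C)O[Si](C)(C)C)C(C)(C)[C@H]1CC[C@@H]1C(C)=C(O[Si](C)(C)C)CC[C@]1(C)O[Si](C)(C)C | intermediate
27 | lithium enolate from 26 (not isolated) | CC1=CC[C@@H]2[C@@H](CC[C@@]2(C)O[Si](C)(C)C)C(C)(C)[C@H]1CC[C@@H]1C(C)=C(O[Li])CC[C@]1(C)O[Si](C)(C)C | intermediate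
28 | bis(trimethylsilyl) ether of 29 (epoxide epimers, not isolated) | CC1=CC[C@@H]2[C@@H](CC[C@@]2(C)O[Si](C)(C)C)C(C)(C)[C@H]1CC[C@@H]1[C@@](C)(CCC3OC3(C)C)C(=O)CC[C@]1(C)O[Si](C)(C)C | intermediate
29 | (2R,3R,4S)-2-[2-(3,3-dimethyloxiran-2-yl)ethyl]-4-hydroxy-3-{2-[(1R,3aR,5S,8aR)-1-hydroxy-1,4,4,6-tetramethyl-1,2,3,3a,4,5,8,8a-octahydroazulen-5-yl]ethyl}-2,4-dimethylcyclohexan-1-one (epoxide epimers) | CC1=CC[C@@H]2[C@@H](CC[C@@]2(C)O)C(C)(C)[C@H]1CC[C@@H]1[C@@](C)(CCC3OC3(C)C)C(=O)CC[C@]1(C)O | intermediate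
30 | (1S,2R,3R,4R)-3-[2-(3,3-dimethyloxiran-2-yl)ethyl]-2-{2-[(1R,3aR,5S,8aR)-1-hydroxy-1,4,4,6-tetramethyl-1,2,3,3a,4,5,8,8a-octahydroazulen-5-yl]ethyl}-1,3-dimethylcyclohexane-1,4-diol (epoxide epimers, not isolated) | CC1=CC[C@@H]2[C@@H](CC[C@@]2(C)O)C(C)(C)[C@H]1CC[C@@H]1[C@@](C)(CCC3OC3(C)C)[C@H](O)CC[C@]1(C)O | intermediate
31 | (5aR,6R,7S,9aR)-6-{2-[(1R,3aR,5S,8aR)-1-hydroxy-1,4,4,6-tetramethyl-1,2,3,3a,4,5,8,8a-octahydroazulen-5-yl]ethyl}-2,2,5a,7-tetramethyldecahydrobenzo[b]oxepine-3,7-diol (C-3 epimers) | CC1=CC[C@@H]2[C@@H](CC[C@@]2(C)O)C(C)(C)[C@H]1CC[C@@H]1[C@@]2(C)CCC(O)C(C)(C)O[C@@H]2CC[C@]1(C)O | intermediate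
32 | target | CC1=CC[C@@H]2[C@@H](CC[C@@]2(C)O)C(C)(C)[C@H]1CC[C@@H]1[C@@]2(C)CCC(=O)C(C)(C)O[C@@H]2CC[C@]1(C)O | target

**Step count**
Total: 21 steps. Longest linear sequence: 16 steps (steps 1–12, then 18–21).

**Three steps most likely to fail**

Step 6. The nucleophile must attack the secondary epoxide carbon on the face that also carries the neighbouring tert-alkyl group, while the other epoxide carbon is tertiary. The fallback sets out from 7 and comes back at 10. Epoxide 7 is opened with the lithium acetylide of 2-methylbut-1-en-3-yne activated by BF3·OEt2 (THF, −78 °C), a slim sp nucleophile that carries the whole three-carbon unit, to give (1R,2S,3R)-1-methyl-2-(3-methylbut-3-en-1-yn-1-yl)-3-(2-methylbut-3-en-2-yl)cyclopentan-1-ol F1. Hydration of the conjugated enyne (Ph3PAuNTf2 cat., aqueous dioxane) places the carbonyl on the alkyne carbon next to the propenyl group and gives 10, so the nitrile and its Grignard addition are bypassed.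

Step 18. Directed conjugate addition is known for 4-oxido enones without an α-substituent; here the enone carries an α-methyl group and the Grignard reagent is a precious fragment. The fallback sets out from 1 (and from 24, made from 16 as in step 18) and comes back at 26; it moves the α-methyl to after the addition. Ozonolysis of 1 at the trisubstituted olefin (O3, CH2Cl2/MeOH, −78 °C; Me2S) gives (5S)-5-ethenyl-5-methyloxolan-2-ol F2. Vinylmagnesium bromide gives (3S)-3-methylocta-1,7-diene-3,6-diol F3. Ring-closing metathesis with the second-generation Grubbs catalyst gives (4S)-4-methylcyclohex-2-ene-1,4-diol F4, and MnO2 gives (4S)-4-hydroxy-4-methylcyclohex-2-en-1-one F5. Directed addition of 24 to the magnesium alkoxide of this unhindered enone gives the magnesium enolate of the adduct F6, which is methylated in the flask (MeI, HMPA) to the 2-methyl ketone (2RS,3R,4S)-4-hydroxy-3-{2-[(1R,3aR,5S,8aR)-1-hydroxy-1,4,4,6-tetramethyl-1,2,3,3a,4,5,8,8a-octahydroazulen-5-yl]ethyl}-2,4-dimethylcyclohexan-1-one F7. Me3SiI/(Me3Si)2NH then forms the more substituted silyl enol ether and silylates both tertiary hydroxyls, which is 26.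

Step 19. A tetrasubstituted enolate flanked by a branched carbon must be alkylated by an unactivated primary iodide to make a quaternary centre. The fallback sets out from 26 and comes back at 29. Mukaiyama–Michael addition of 26 to acrolein (BF3·OEt2, CH2Cl2, −78 °C; dilute HCl work-up, which also removes the silyl groups) forms the quaternary centre with a far more reactive electrophile, again anti to the neighbouring chain, and gives 3-[(1R,2R,3S)-3-hydroxy-2-{2-[(1R,3aR,5S,8aR)-1-hydroxy-1,4,4,6-tetramethyl-1,2,3,3a,4,5,8,8a-octahydroazulen-5-yl]ethyl}-1,3-dimethyl-6-oxocyclohexyl]propanal F8. Diphenylsulfonium isopropylide (from isopropyldiphenylsulfonium tetrafluoroborate and t-BuLi, THF, −78 °C, excess) transfers isopropylidene to the aldehyde only, the ketone being flanked by a quaternary carbon, and gives epoxide 29.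

**Further compounds**
F1 | step 6 | (1R,2S,3R)-1-methyl-2-(3-methylbut-3-en-1-yn-1-yl)-3-(2-methylbut-3-en-2-yl)cyclopentan-1-ol | C=C(C)C#C[C@@H]1[C@H](C(C)(C)C=C)CC[C@@]1(C)O
F2 | step 18 | (5S)-5-ethenyl-5-methyloxolan-2-ol | C=C[C@]1(C)CCC(O)O1
F3 | step 18 | (3S)-3-methylocta-1,7-diene-3,6-diol | C=CC(O)CC[C@@](C)(C=C)O
F4 | step 18 | (4S)-4-methylcyclohex-2-ene-1,4-diol | C[C@@]1(O)C=CC(O)CC1
F5 | step 18 | (4S)-4-hydroxy-4-methylcyclohex-2-en-1-one | C[C@@]1(O)C=CC(=O)CC1
F6 | step 18 | magnesium enolate of the conjugate adduct of 24 and F5 | CC1=CC[C@@H]2[C@@H](CC[C@@]2(C)O[Mg]Cl)C(C)(C)[C@H]1CC[C@@H]1C=C(O[Mg]I)CC[C@]1(C)O[Mg]Cl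
F7 | step 18 | (2RS,3R,4S)-4-hydroxy-3-{2-[(1R,3aR,5S,8aR)-1-hydroxy-1,4,4,6-tetramethyl-1,2,3,3a,4,5,8,8a-octahydroazulen-5-yl]ethyl}-2,4-dimethylcyclohexan-1-one | CC1=CC[C@@H]2[C@@H](CC[C@@]2(C)O)C(C)(C)[C@H]1CC[C@@H]1C(C)C(=O)CC[C@]1(C)O
F8 | step 19 | 3-[(1R,2R,3S)-3-hydroxy-2-{2-[(1R,3aR,5S,8aR)-1-hydroxy-1,4,4,6-tetramethyl-1,2,3,3a,4,5,8,8a-octahydroazulen-5-yl]ethyl}-1,3-dimethyl-6-oxocyclohexyl]propanal | CC1=CC[C@@H]2[C@@H](CC[C@@]2(C)O)C(C)(C)[C@H]1CC[C@@H]1[C@@](C)(CCC=O)C(=O)CC[C@]1(C)O
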